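The leftover I looked at first was what Saturday's flask had not made. At 51 h its target read 0.4695 M from 0.800 M of starting material, the limiting reagent there against 0.880 M of partner, which gives a shortfall of 41.3 %. By shortfall I mean the share of the starting material charged that does not stand as target at a given time, whatever has become of it.

| flask | starting material | partner | time |
|---|---|---|---|
| Saturday's | 0.800 M | 0.880 M |  |
| Wednesday's | 0.320 M | 0.400 M |  |
| Friday's | 0.800 M | 1.30 M |  |
| Tuesday's | 0.800 M | 1.80 M | 51 h |

| Saturday's run: time / h | Saturday's run: [target] / M | Wednesday's run: time / h | Wednesday's run: [target] / M | Friday's run: time / h | Friday's run: [target] / M |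
|---|---|---|---|---|---|
| 6.4 | 0.1719 | 6.4 | 0.0404 | 6.4 | 0.2288 |
| 13 | 0.2781 | 13 | 0.0698 | 13 | 0.3625 |
| 19 | 0.3378 | 19 | 0.0963 | 19 | 0.4429 |
| 26 | 0.3885 | 26 | 0.1141 | 26 | 0.4990 |
| 32 | 0.4207 | 32 | 0.1276 | 32 | 0.5289 |
| 38 | 0.4411 | 38 | 0.1352 | 38 | 0.5524 |
| 45 | 0.4599 | 45 | 0.1438 | 45 | 0.5730 |
| 51 | 0.4695 | 51 | 0.1570 | 51 | 0.5834 |

(readings scatter by 0.002 M)

- Overall: starting material + partner -> target.
- Constant volume, constant temperature.
- "The second partner" is partner.
- An order is taken over about fifteen percent of the charge, up and down.

* how the opening rate goes with [starting material] round the charge of the Saturday's run: the exponent of the rate at two percent of starting material gone to target (one fixed amount of target, the same in the runs compared)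
* how the opening rate goes with [partner] round the charge of the Saturday's run: the exponent of the rate at two percent of starting material gone to target
* target in the Tuesday's run at 51 h, as a share of the starting material charged

The decision was whether Tuesday's flask should carry 1.80 M of partner or stay at Friday's 1.30 M, with the same 0.800 M of starting material. Friday's shortfall at the same hour was 27.1 %, smaller than Saturday's. Those two flasks share their starting material charge and differ in partner charge, so I compared them and set aside Wednesday's flask, which differs from them in both charges.

I worked in logarithms. From Saturday to Friday, the log10 of the partner charge rose by 0.169 and the log10 of the shortfall fell by 0.183. Their ratio is what I called the shortfall exponent, the power of the partner charge by which the shortfall falls at a fixed hour and fixed starting material, and it came to 1.08.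

Two points give a line but no test of it. Still, Tuesday's step is 0.141 in log10 of partner, and multiplying by the exponent takes 0.153 off the log10 of the shortfall. That put Tuesday's shortfall at 19.0 %, a target share of 81.0 %. So the extra 0.500 M of partner was to buy 0.0648 M of target, far more than the 0.002 M scatter of a reading, and I charged it. For the two orders I reckoned nothing of my own.

The forecast gave 0.9 in starting material, 0.8 in partner and 82 % for Tuesday, higher than my share, and it began from the words “The approach to a plateau is the main feature.”

Round Saturday's charge the flask gave an order of 0.88 in starting material and 0.87 in partner, and target in Tuesday's flask at 51 h came to 81.9 %.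

    starting material + partner ⇌ intermediate, settled at all times (0.3110 L mol⁻¹)
    starting material + partner → target (0.07344 L mol⁻¹ h⁻¹)
    starting material → decomposed substrate (0.008892 h⁻¹)
    2 starting material → homo dimer (0.01958 L mol⁻¹ h⁻¹)

Tuesday's shortfall was 18.1 %, which is 0.90 percentage points under the 19.0 % that the exponent 1.08 gave. In the same Tuesday run, target stands at 87.5 % without the path to decomposed substrate and at 89.0 % without the path to homo dimer. These two paths, acting together, are a reason for what is missing from Tuesday's target: taking away the path to decomposed substrate restores 31 % of what is missing, and taking away the path to homo dimer restores 39 %.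

The runs stem from a simulated flask for substances that don't exist.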